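The runs were computed for substances that don't exist, and the scatter is random.

Slowness showed in the alpha run as a steady supply: open intermediate and target together climbed at a nearly even pace. I called that pace the feed F, the mean rate at which charged solid substrate reaches open intermediate or target while solid is left, and I replaced the curve by this mean after a lag t_L.

| flask | solid substrate | partner | remark | time |
|---|---|---|---|---|
| theta | 0.049 M | 0.0088 M | run made earlier |  |
| delta | 0.049 M | 0.16 M | run made earlier |  |
| alpha | 0.067 M | 0.0539 M | run made earlier |  |
| east | 0.20 M | 0.200 M |  | 2.5 d |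
| north | 0.025 M | 0.150 M |  | 2.5 d |
| north-west | 0.015 M | 0.0150 M |  | 2.5 d |
| west | 0.15 M | 0.0250 M |  | 2.5 d |
| south | 0.049 M | 0.0539 M |  | 2.5 d |

| run | time / h | open intermediate / % | target / % |
|---|---|---|---|
| theta | 5.00 | 6.7 | 0.1 |
| theta | 10.0 | 20.7 | 0.6 |
| theta | 15.0 | 38.2 | 2.0 |
| theta | 20.0 | 51.6 | 4.0 |
| theta | 25.0 | 62.2 | 10.0 |
| theta | 30.0 | 70.0 | 10.5 |
| delta | 2.50 | 2.7 | 0 |
| delta | 4.00 | 4.2 | 1.0 |
| delta | 6.00 | 7.2 | 2.3 |
| delta | 10.0 | 11.0 | 8.2 |
| delta | 20.0 | 14.9 | 42.4 |
| delta | 30.0 | 8.5 | 71.2 |
| alpha | 6.00 | 5.0 | 0.7 |
| alpha | 12.0 | 15.6 | 4.1 |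
| alpha | 20.0 | 25.3 | 16.9 |
| alpha | 25.0 | 29.0 | 26.3 |
| alpha | 30.0 | 32.3 | 35.2 |

(scatter of a reading: 1 percentage point)

- all flasks from highest to lowest amount of open intermediate, in percent of the solid substrate charged, at 2.5 d (east / north / north-west / west / south)
- the same order at 6.0 h (east / north / north-west / west / south)
- the amount of open intermediate, in percent of the solid substrate charged of the flask you put first, at 2.5 d
- the amount of open intermediate, in percent of the solid substrate charged of the flask you put last, at 2.5 d

I read the feed from the alpha readings between 12.0 h and 30.0 h, and took the lag from the amount formed by the first of these: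

F = 0.00178 M h⁻¹
t_L = 4.58 h

The delta run, with more partner and less solid substrate, gave 0.00187 M h⁻¹, so I kept the alpha F for west. Each target uses one second intermediate, made from one partner, so in west I reckoned, with t the time:

formed = F(t − t_L) = 0.0986 M
left = formed − partner = 0.0736 M, or 49.1 % of the charge

Partner was my limiting reagent in west. From the delta readings between 20.0 h and 30.0 h, taking its partner as activated, I read a coupling constant k = 0.0310 M⁻¹ min⁻¹. The ladder for west then ran:

lag: 4.58 h
coupling, 1/(k·left): 7.30 h
feed matches partner, partner/F: 14.1 h
asked time: 60 h
whole charge fed, t_L + charge/F: 88.9 h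

In west, feeding the whole charge reckoned longer than the asked time, and the coupling was quicker than the time remaining after partner was matched.

The forecast gave west > north-west > south > east > north at 2.5 d and north-west > north > south > west > east at 6.0 h, with 50 % first and 0.5 % last, and said of west that “partner caps target at 0.025 M”. My own share for west was 49.1 %.

The simulation gave west > north-west > south > east > north and north-west > north > south > west > east, with 50.6 % and 0.585 %.

    starting material → open intermediate (k = 0.00130 min⁻¹)
    solid substrate ⇌ starting material, rate k2*(cs2 - [starting material]) while solid is left; crystals form when [starting material] > cs2 (solubility = 37.0 mM, k = 0.00220 min⁻¹)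
    open intermediate + second intermediate → target (k = 0.0320 M⁻¹ min⁻¹)
    partner → second intermediate (k = 0.00170 min⁻¹)

At 2.50 d, west held 0.100 M as open intermediate and target, against my 0.0986 M. A flask like west with 0.062 M of partner reckons to 24.4 % open intermediate, and it held 29.9 %. At 2.50 d that flask still had 0.00653 M of second intermediate, which is 4.35 % of its solid substrate charge, and its target stood at 36.9 %. With the other charges of west and the time held, open intermediate and target were level at 0.0548 M of partner.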